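**Strategy.** In germacrane numbering the target is a ten-membered carbocycle (C1–C10) trans-fused at C6–C7 to an α-methylene-γ-butyrolactone (ring O–C6–C7–C11–C12, exocyclic C13). Everything rests on the C7–C8 bond: the carbinol carbon C8 sits next to the lactone β-carbon C7 and the C11=C13 methylene, the retron of a carbonyl allylation. An intramolecular Nozaki–Hiyama–Kishi reaction of a 3-(bromomethyl)butenolide onto a tethered C8 aldehyde closes the ten-membered ring, sets C7 and C8 and unveils the methylene lactone in one operation. Its precursor is an open-chain butenolide dialdehyde; C8, formed as the epimer, is inverted during Mitsunobu esterification.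

Key step: step 13

Remark on numbering: germacrane numbering is used for all intermediates (C6 lactone carbinol, C7 ring fusion, C8 acyloxy carbinol, C9 hydroxy carbinol, C14 formyl carbon on C10, C15 hydroxymethyl carbon on C4, C12 lactone carbonyl); TBS = tert-butyldimethylsilyl, TES = triethylsilyl.

Assumption: the zinc complex of (R,R)-ProPhenol is taken to deliver the 4S carbinol 13 in step 6; if the sense of induction is the opposite, the (S,S)-ligand is used.

Remark: aldol 5 is carried on as a mixture of carbinol epimers, because that centre becomes sp2 in step 3.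

**Step 1**
Reactants: 1 (S)-3-hydroxy-γ-butyrolactone
Product: 2 (4S)-4-[(tert-butyldimethylsilyl)oxy]dihydrofuran-2(3H)-one
Conditions: TBSCl, imidazole, DMF, 0 °C → rt
Reagents that add atoms: tert-butyldimethylsilyl chloride, CC(C)(C)[Si](C)(C)Cl
Why: Imidazole-promoted silylation of the secondary hydroxyl; no stereocentre is formed and C9 keeps its S configuration from the chiral pool.

**Step 2**
Reactants: 2 (4S)-4-[(tert-butyldimethylsilyl)oxy]dihydrofuran-2(3H)-one; 3 acrolein
Product: 5 (3S,4S)-4-[(tert-butyldimethylsilyl)oxy]-3-(1-hydroxyprop-2-en-1-yl)dihydrofuran-2(3H)-one (3,4-trans, both carbinol epimers), via lithium enolate 4 (not isolated)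
Conditions: LiN(i-Pr)2, THF, −78 °C; then 3, −78 °C; aq. NH4Cl
Reagents that add atoms: lithium diisopropylamide, [Li+].CC(C)[N-]C(C)C (lithium of intermediate 4 only)
Why: Aldol addition of the lactone lithium enolate to the enal carbonyl at −78 °C, where β-elimination of the silyloxide is slow; the aldehyde adds trans to the C9 silyloxy group and the new carbinol centre is left uncontrolled because it becomes sp2 in step 3.

**Step 3**
Reactants: 5 (3S,4S)-4-[(tert-butyldimethylsilyl)oxy]-3-(1-hydroxyprop-2-en-1-yl)dihydrofuran-2(3H)-one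
Product: 7 (3E,4S)-3-allylidene-4-[(tert-butyldimethylsilyl)oxy]dihydrofuran-2(3H)-one, via allylic mesylate 6 (not isolated)
Conditions: MsCl, Et3N, CH2Cl2, 0 °C; then DBU, 0 °C → rt
Reagents that add atoms: methanesulfonyl chloride, CS(=O)(=O)Cl (its atoms are in intermediate 6 only)
Why: Mesylation followed by base-mediated E1cB elimination (aldol condensation) should give the exocyclic alkylidene as the thermodynamically favoured E isomer (vinyl anti to the lactone carbonyl, hence C2 cis to C9); any minor Z isomer is removed by chromatography.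

**Step 4**
Reactants: 7 (3E,4S)-3-allylidene-4-[(tert-butyldimethylsilyl)oxy]dihydrofuran-2(3H)-one
Product: 8 (2Z,3S)-2-allylidene-3-[(tert-butyldimethylsilyl)oxy]butane-1,4-diol
Conditions: i-Bu2AlH (4 equiv), CH2Cl2, −78 → 0 °C; aq. potassium sodium tartrate
Reagents that add atoms: none
Why: Exhaustive 1,2-reduction of the unsaturated lactone by the aluminium hydride (through the lactol) gives the allylic 1,4-diol without touching the diene, the silyl ether or C9.

**Step 5**
Reactants: 8 (2Z,3S)-2-allylidene-3-[(tert-butyldimethylsilyl)oxy]butane-1,4-diol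
Product: 9 (2Z,3S)-2-allylidene-3-[(tert-butyldimethylsilyl)oxy]-1,4-bis[(triethylsilyl)oxy]butane
Conditions: TESCl, imidazole, CH2Cl2, 0 °C
Reagents that add atoms: chlorotriethylsilane, CC[Si](Cl)(CC)CC
Why: Silylation of both primary hydroxyls as triethylsilyl ethers, chosen because primary TES ethers can later be removed in the presence of the TBS ethers.

**Step 6**
Reactants: 10 (E)-crotonaldehyde; 11 tert-butyldimethyl(prop-2-yn-1-yloxy)silane
Product: 13 (4S,5E)-1-[(tert-butyldimethylsilyl)oxy]hept-5-en-2-yn-4-ol, via methylzinc alkynylide 12 (not isolated)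
Conditions: 11, Me2Zn, (R,R)-ProPhenol (20 mol%), Ph3P=O (40 mol%), toluene, 0 °C; then 10, 4 °C; aq. NH4Cl
Reagents that add atoms: dimethylzinc, C[Zn]C (methylzinc unit of intermediate 12 only)
Why: Zinc–ProPhenol-catalysed enantioselective alkynylation of an α,β-unsaturated aldehyde: the chiral dinuclear zinc complex delivers the alkynyl group to one face of the aldehyde and sets the C6 carbinol centre (4S here, 6R once the lactone is in place).

**Step 7**
Reactants: 13 (4S,5E)-1-[(tert-butyldimethylsilyl)oxy]hept-5-en-2-yn-4-ol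
Product: 15 (2Z,4S,5E)-1-[(tert-butyldimethylsilyl)oxy]-2-iodohepta-2,5-dien-4-ol, via sodium alkenylalanate 14 (not isolated)
Conditions: NaAlH2(OCH2CH2OMe)2, THF, 0 °C → rt; then I2, THF, −78 °C
Reagents that add atoms: iodine, [I][I]; NaAlH2(OCH2CH2OMe)2, [Na+].COCCO[AlH2-]OCCOC (in intermediate 14 only)
Why: Hydroxyl-directed trans-hydroalumination of the propargylic alcohol places aluminium on the distal alkyne carbon within a five-membered alanate, and iodinolysis with retention gives the vinyl iodide with iodine cis to the carbinol carbon, which fixes the C4=C5 geometry.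

**Step 8**
Reactants: 9 (2Z,3S)-2-allylidene-3-[(tert-butyldimethylsilyl)oxy]-1,4-bis[(triethylsilyl)oxy]butane; 15 (2Z,4S,5E)-1-[(tert-butyldimethylsilyl)oxy]-2-iodohepta-2,5-dien-4-ol
Product: 17 (2E,4S,5E,9Z,11S)-11-[(tert-butyldimethylsilyl)oxy]-6-{[(tert-butyldimethylsilyl)oxy]methyl}-12-[(triethylsilyl)oxy]-10-{[(triethylsilyl)oxy]methyl}dodeca-2,5,9-trien-4-ol, via B-alkyl-9-BBN 16 (not isolated)
Conditions: 9 (slight excess), 9-BBN, THF, 0 °C → rt; then 15, Pd(dppf)Cl2 (5 mol%), AsPh3, Cs2CO3, DMF/H2O, rt
Reagents that add atoms: 9-borabicyclo[3.3.1]nonane, B1C2CCCC1CCC2 (in intermediate 16 only)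
Why: Anti-Markovnikov hydroboration of the terminal vinyl group of the diene with 9-BBN (the trisubstituted olefin is too hindered) followed by B-alkyl Suzuki–Miyaura coupling, which proceeds with retention at the vinyl iodide so that C3 ends cis to C6; the free C6 hydroxyl is tolerated.

**Step 9**
Reactants: 17 the C6 alcohol of step 8; 18 2-(bromomethyl)acrylic acid
Product: 19 2-(bromomethyl)acrylate ester of 17 at O6
Conditions: DCC, DMAP (cat.), CH2Cl2, −20 → 0 °C
Reagents that add atoms: none
Why: Steglich esterification of the only free hydroxyl; low temperature and a catalytic amount of DMAP limit SN2′ attack on the allylic bromide, and C6 is not touched.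

**Step 10**
Reactants: 19 2-(bromomethyl)acrylate ester of 17
Product: 20 (5R)-3-(bromomethyl)-5-[(1E,5Z,7S)-7-[(tert-butyldimethylsilyl)oxy]-2-{[(tert-butyldimethylsilyl)oxy]methyl}-8-[(triethylsilyl)oxy]-6-{[(triethylsilyl)oxy]methyl}octa-1,5-dien-1-yl]furan-2(5H)-one
Conditions: second-generation Grubbs catalyst (10 mol%), CH2Cl2, 40 °C, 5 mM
Reagents that add atoms: none
Why: Ring-closing metathesis between the propenyl group and the 1,1-disubstituted acrylate olefin closes the five-membered butenolide with loss of propene, the two trisubstituted olefins being too hindered to compete.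

**Step 11**
Reactants: 20 the bis-TES bromobutenolide
Product: 21 (5R)-3-(bromomethyl)-5-[(1E,5Z,7S)-7-[(tert-butyldimethylsilyl)oxy]-2-{[(tert-butyldimethylsilyl)oxy]methyl}-8-hydroxy-6-(hydroxymethyl)octa-1,5-dien-1-yl]furan-2(5H)-one
Conditions: PPTS, MeOH/CH2Cl2, 0 °C
Reagents that add atoms: none
Why: Acid-catalysed methanolysis (selective desilylation) cleaves the two primary triethylsilyl ethers much faster than the primary and secondary TBS ethers and leaves the allylic bromide and the butenolide untouched at 0 °C.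

**Step 12**
Reactants: 21 the C8,C14-diol
Product: 22 (2S,3E,7E)-8-[(2R)-4-(bromomethyl)-5-oxo-2,5-dihydrofuran-2-yl]-2-[(tert-butyldimethylsilyl)oxy]-7-{[(tert-butyldimethylsilyl)oxy]methyl}-3-formylocta-3,7-dienal
Conditions: (COCl)2, DMSO, CH2Cl2, −78 °C; then i-Pr2NEt, −78 → −30 °C; used at once
Reagents that add atoms: none
Why: Swern oxidation: both hydroxyls are converted into alkoxysulfonium salts before the base is added, so no hydroxy aldehyde is present that could close to a lactol and be over-oxidised, and the hindered amine neither displaces the allylic bromide nor epimerises C9 at low temperature.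

**Step 13**
Reactants: 22 the bromobutenolide dialdehyde
Product: 24 (6R,7R,8R,9S)-9,15-bis[(tert-butyldimethylsilyl)oxy]-8-hydroxy-14-oxogermacra-1(10)E,4E,11(13)-trien-12,6-olide (8α-alcohol; C7 has the spatial arrangement of the target, only its descriptor differs), via allylchromium dichloride 23 (not isolated)
Conditions: CrCl2 (10 equiv), THF, rt, syringe-pump addition of 22 (final 2 mM); aq. NH4Cl
Reagents that add atoms: chromium dichloride, Cl[Cr]Cl (in intermediate 23 only)
Why: Two equivalents of CrCl2 (divalent chromium) reduce the allylic C13–Br bond to the allylchromium dichloride 23 (trivalent chromium), which adds through its γ-carbon C7 to the C8 aldehyde in a six-membered chair (Zimmerman–Traxler) transition state, so that the double bond moves to C11=C13 and the α-methylene lactone appears. The closest known reaction type is the Nozaki–Hiyama–Kishi (Barbier-type) allylation of aldehydes with 3-(bromomethyl)butenolides and 2-(alkoxycarbonyl)allyl halides, which is also established for closing ten-membered germacranolide rings. One ring is closed, the ten-membered carbocycle C1–C10, in the exo mode at the aldehyde carbon (10-exo-trig: C8 becomes a ring atom, its oxygen stays outside). C7 is controlled by C6: the aldehyde, tethered through C5, attacks the butenolide face anti to the C5 substituent, which avoids an eclipsed C5–C6–C7–C8 array and gives the trans-fused lactone; C8 is controlled by the chair, in which the ring holds C6 trans to the CH2Cr arm and C9 sits equatorial (anti adduct), reinforced by Felkin–Anh attack anti to the C9–OTBS bond, and both models predict the 8R (8α) carbinol, the C8 epimer of the target, which step 14 inverts. The step needs chemoselectivity for the C8 aldehyde over the C14 enal, secured by the higher electrophilicity of the α-silyloxy aldehyde and by the fact that closure onto C14 would put the C1=C10 double bond trans in a nine-membered ring, γ-regioselectivity, inherent in the cyclic transition state, and ring closure over oligomerisation, secured by slow addition at high dilution and by the two cis-configured trisubstituted olefins that fold the chain.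

**Step 14**
Reactants: 24 the 8R macrocyclic alcohol; 25 (S)-2-methylbutanoic acid
Product: 26 (6R,7S,8S,9S)-9,15-bis[(tert-butyldimethylsilyl)oxy]-8-{[(2S)-2-methylbutanoyl]oxy}-14-oxogermacra-1(10)E,4E,11(13)-trien-12,6-olide
Conditions: PPh3, DIAD, toluene, 0 °C → rt (acid and alcohol premixed)
Reagents that add atoms: none
Why: Mitsunobu esterification: the C8 hydroxyl, the only free one, is activated as its oxyphosphonium salt and displaced by the carboxylate in an SN2 step, which inverts C8 from R to S and leaves the stereocentre of the acid untouched.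

**Step 15**
Reactants: 26 the bis-TBS ester
Product: 27 target, (6R,7S,8S,9S)-9,15-dihydroxy-8-{[(2S)-2-methylbutanoyl]oxy}-14-oxogermacra-1(10)E,4E,11(13)-trien-12,6-olide
Conditions: HF·pyridine, pyridine, THF, 0 °C → rt
Reagents that add atoms: none
Why: Fluoride-induced desilylation of both TBS ethers under buffered, non-basic conditions that spare the α-methylene lactone, the enal and the C8 ester and avoid acyl migration to O9.

**Compound list**

1 | (S)-3-hydroxy-γ-butyrolactone | O=C1C[C@H](O)CO1 | starting material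
2 | (4S)-4-[(tert-butyldimethylsilyl)oxy]dihydrofuran-2(3H)-one | O=C1C[C@H](O[Si](C)(C)C(C)(C)C)CO1 | intermediate
3 | acrolein | C=CC=O | starting material
4 | lithium enolate of 2 | [Li+].[O-]C1=C[C@H](O[Si](C)(C)C(C)(C)C)CO1 | intermediate (not isolated)
5 | (3S,4S)-4-[(tert-butyldimethylsilyl)oxy]-3-(1-hydroxyprop-2-en-1-yl)dihydrofuran-2(3H)-one, carbinol epimers | O=C1OC[C@@H](O[Si](C)(C)C(C)(C)C)[C@@H]1C(O)C=C | intermediate
6 | methanesulfonate of 5 | O=C1OC[C@@H](O[Si](C)(C)C(C)(C)C)[C@@H]1C(OS(C)(=O)=O)C=C | intermediate (not isolated)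
7 | (3E,4S)-3-allylidene-4-[(tert-butyldimethylsilyl)oxy]dihydrofuran-2(3H)-one | O=C1OC[C@@H](O[Si](C)(C)C(C)(C)C)/C1=C\C=C | intermediate
8 | (2Z,3S)-2-allylidene-3-[(tert-butyldimethylsilyl)oxy]butane-1,4-diol | C=C/C=C(/CO)[C@H](O[Si](C)(C)C(C)(C)C)CO | intermediate
9 | (2Z,3S)-2-allylidene-3-[(tert-butyldimethylsilyl)oxy]-1,4-bis[(triethylsilyl)oxy]butane | C=C/C=C(/CO[Si](CC)(CC)CC)[C@H](O[Si](C)(C)C(C)(C)C)CO[Si](CC)(CC)CC | intermediate
10 | (E)-crotonaldehyde | C/C=C/C=O | starting material
11 | tert-butyldimethyl(prop-2-yn-1-yloxy)silane | C#CCO[Si](C)(C)C(C)(C)C | starting material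
12 | methylzinc alkynylide of 11 | C[Zn]C#CCO[Si](C)(C)C(C)(C)C | intermediate (not isolated)
13 | (4S,5E)-1-[(tert-butyldimethylsilyl)oxy]hept-5-en-2-yn-4-ol | O[C@@H](/C=C/C)C#CCO[Si](C)(C)C(C)(C)C | intermediate
14 | sodium alkenylalanate (five-membered oxaaluminate from 13) | [Na+].COCCO[Al-]1(OCCOC)O[C@@H](/C=C/C)C=C1CO[Si](C)(C)C(C)(C)C | intermediate (not isolated)
15 | (2Z,4S,5E)-1-[(tert-butyldimethylsilyl)oxy]-2-iodohepta-2,5-dien-4-ol | O[C@@H](/C=C/C)/C=C(\I)CO[Si](C)(C)C(C)(C)C | intermediate
16 | B-alkyl-9-BBN from 9 (boron on C3) | C(C/C=C(/CO[Si](CC)(CC)CC)[C@H](O[Si](C)(C)C(C)(C)C)CO[Si](CC)(CC)CC)B1C2CCCC1CCC2 | intermediate (not isolated)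
17 | (2E,4S,5E,9Z,11S)-11-[(tert-butyldimethylsilyl)oxy]-6-{[(tert-butyldimethylsilyl)oxy]methyl}-12-[(triethylsilyl)oxy]-10-{[(triethylsilyl)oxy]methyl}dodeca-2,5,9-trien-4-ol | O[C@@H](/C=C/C)/C=C(/CO[Si](C)(C)C(C)(C)C)CC/C=C(/CO[Si](CC)(CC)CC)[C@H](O[Si](C)(C)C(C)(C)C)CO[Si](CC)(CC)CC | intermediate
18 | 2-(bromomethyl)acrylic acid | C=C(CBr)C(=O)O | starting material
19 | 2-(bromomethyl)acrylate ester of 17 | C=C(CBr)C(=O)O[C@@H](/C=C/C)/C=C(/CO[Si](C)(C)C(C)(C)C)CC/C=C(/CO[Si](CC)(CC)CC)[C@H](O[Si](C)(C)C(C)(C)C)CO[Si](CC)(CC)CC | intermediate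
20 | (5R)-3-(bromomethyl)-5-[(1E,5Z,7S)-7-[(tert-butyldimethylsilyl)oxy]-2-{[(tert-butyldimethylsilyl)oxy]methyl}-8-[(triethylsilyl)oxy]-6-{[(triethylsilyl)oxy]methyl}octa-1,5-dien-1-yl]furan-2(5H)-one | O=C1O[C@H](/C=C(/CO[Si](C)(C)C(C)(C)C)CC/C=C(/CO[Si](CC)(CC)CC)[C@H](O[Si](C)(C)C(C)(C)C)CO[Si](CC)(CC)CC)C=C1CBr | intermediate
21 | (5R)-3-(bromomethyl)-5-[(1E,5Z,7S)-7-[(tert-butyldimethylsilyl)oxy]-2-{[(tert-butyldimethylsilyl)oxy]methyl}-8-hydroxy-6-(hydroxymethyl)octa-1,5-dien-1-yl]furan-2(5H)-one | O=C1O[C@H](/C=C(/CO[Si](C)(C)C(C)(C)C)CC/C=C(/CO)[C@H](O[Si](C)(C)C(C)(C)C)CO)C=C1CBr | intermediate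
22 | (2S,3E,7E)-8-[(2R)-4-(bromomethyl)-5-oxo-2,5-dihydrofuran-2-yl]-2-[(tert-butyldimethylsilyl)oxy]-7-{[(tert-butyldimethylsilyl)oxy]methyl}-3-formylocta-3,7-dienal | O=C1O[C@H](/C=C(/CO[Si](C)(C)C(C)(C)C)CC/C=C(/C=O)[C@H](O[Si](C)(C)C(C)(C)C)C=O)C=C1CBr | intermediate
23 | allylchromium dichloride from 22 (trivalent chromium on C13) | O=C1O[C@H](/C=C(/CO[Si](C)(C)C(C)(C)C)CC/C=C(/C=O)[C@H](O[Si](C)(C)C(C)(C)C)C=O)C=C1C[Cr](Cl)Cl | intermediate (not isolated)
24 | (6R,7R,8R,9S)-9,15-bis[(tert-butyldimethylsilyl)oxy]-8-hydroxy-14-oxogermacra-1(10)E,4E,11(13)-trien-12,6-olide | C=C1C(=O)O[C@@H]2/C=C(/CO[Si](C)(C)C(C)(C)C)CC/C=C(/C=O)[C@H](O[Si](C)(C)C(C)(C)C)[C@H](O)[C@@H]12 | intermediate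
25 | (S)-2-methylbutanoic acid | CC[C@H](C)C(=O)O | starting material
26 | (6R,7S,8S,9S)-9,15-bis[(tert-butyldimethylsilyl)oxy]-8-{[(2S)-2-methylbutanoyl]oxy}-14-oxogermacra-1(10)E,4E,11(13)-trien-12,6-olide | C=C1C(=O)O[C@@H]2/C=C(/CO[Si](C)(C)C(C)(C)C)CC/C=C(/C=O)[C@H](O[Si](C)(C)C(C)(C)C)[C@@H](OC(=O)[C@@H](C)CC)[C@@H]12 | intermediate
27 | (6R,7S,8S,9S)-9,15-dihydroxy-8-{[(2S)-2-methylbutanoyl]oxy}-14-oxogermacra-1(10)E,4E,11(13)-trien-12,6-olide | C=C1C(=O)O[C@@H]2/C=C(/CO)CC/C=C(/C=O)[C@H](O)[C@@H](OC(=O)[C@@H](C)CC)[C@@H]12 | target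

**Totals and risks**

Total step count: 15. Longest linear sequence: 13 steps (steps 1–5 and 8–15, from 1); the second branch (steps 6–7) joins at step 8.

Step 13 (key ring closure). What may go wrong is intermolecular allylation or protodemetalation of the allylchromium outrunning the entropically costly ten-membered ring closure, and erosion of facial selectivity at C8. The fallback sets out from 22 and replaces reductive metalation by a boron-based, thermal allylation. Pd2(dba)3 (zerovalent palladium, catalytic) and bis(pinacolato)diboron in toluene at room temperature convert the allylic bromide into the allylboronate F1. F1 closes the same C7–C8 bond in the same flask under high dilution by closed-chair allylboration of the C8 aldehyde, with the same stereochemical model and no reductant or strong Lewis acid present. Aqueous work-up of the borate comes back to the route at 24. Should the ring closure deliver the 8S carbinol instead, it is esterified without inversion by the last operation of the next fallback.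

Step 14 (inverting esterification). What may go wrong is elimination of the activated C8 oxygen towards C7, failure of the carboxylate to displace at the hindered ring carbinol, or activation of a transannular O8–C14 hemiacetal should the hydroxy enal close. Closure is expected to be disfavoured, because it needs C8 coplanar with C14, a transoid C8–C9–C10=C1 torsion that the ring with its cis C1=C10 olefin resists. The fallback sets out from 24 and separates inversion from acylation. Tf2O and pyridine (CH2Cl2, −20 °C) give the triflate F2. Tetrabutylammonium nitrite in toluene (Lattrell–Dax inversion, a small and weakly basic nucleophile) displaces it to the inverted nitrite ester F3, which hydrolyses on work-up to the 8S alcohol F4. Steglich esterification of F4 with acid 25 (DCC, DMAP, CH2Cl2, 0 °C) comes back to the route at 26.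

Step 6 (enantioselective alkynylation). What may go wrong is insufficient enantiofacial discrimination, or the opposite sense of induction, with the small enal. The fallback sets out from 10 and 11 and uses resolution instead of asymmetric addition. The lithium acetylide of 11 (n-BuLi, THF, −78 °C) adds to 10 to give the racemic alcohol F5. Sharpless kinetic resolution [Ti(OiPr)4, diisopropyl L-(+)-tartrate, t-BuOOH, 4 Å molecular sieves, CH2Cl2, −20 °C] epoxidises the 4R enantiomer to the erythro epoxy alcohol F6 and leaves the 4S alcohol, so the route is rejoined at 13.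

**Further compounds**

F1 | step 13 | allylboronate of 22 (pinacolboryl in place of bromine on C13) | O=C1O[C@H](/C=C(/CO[Si](C)(C)C(C)(C)C)CC/C=C(/C=O)[C@H](O[Si](C)(C)C(C)(C)C)C=O)C=C1CB1OC(C)(C)C(C)(C)O1
F2 | step 14 | 8-O-trifluoromethanesulfonate of 24 (8R) | C=C1C(=O)O[C@@H]2/C=C(/CO[Si](C)(C)C(C)(C)C)CC/C=C(/C=O)[C@H](O[Si](C)(C)C(C)(C)C)[C@H](OS(=O)(=O)C(F)(F)F)[C@@H]12
F3 | step 14 | inverted 8-O-nitrite ester (8S) | C=C1C(=O)O[C@@H]2/C=C(/CO[Si](C)(C)C(C)(C)C)CC/C=C(/C=O)[C@H](O[Si](C)(C)C(C)(C)C)[C@@H](ON=O)[C@@H]12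
F4 | step 14 | 8S (8β) alcohol, C8 epimer of 24 | C=C1C(=O)O[C@@H]2/C=C(/CO[Si](C)(C)C(C)(C)C)CC/C=C(/C=O)[C@H](O[Si](C)(C)C(C)(C)C)[C@@H](O)[C@@H]12
F5 | step 6 | racemic (5E)-1-[(tert-butyldimethylsilyl)oxy]hept-5-en-2-yn-4-ol | OC(/C=C/C)C#CCO[Si](C)(C)C(C)(C)C
F6 | step 6 | (4S,5S,6S)-1-[(tert-butyldimethylsilyl)oxy]-5,6-epoxyhept-2-yn-4-ol (erythro epoxy alcohol from the 4R enantiomer of 13) | C[C@@H]1O[C@H]1[C@@H](O)C#CCO[Si](C)(C)C(C)(C)C
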